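## Structural features

The target is a lignan of the 9,9'-epoxy type: a tetrahydrofuran (O1, C2, C3, C4, C5) that carries its only two substituents on C3 and C4, trans to each other. C4 (R) bears a 4-hydroxy-3,5-dimethoxybenzyl group, and C3 (R) bears an exocyclic secondary carbinol carbon (S) that holds the second 4-hydroxy-3,5-dimethoxyphenyl ring. The three stereocentres are contiguous (C4, C3, carbinol carbon), two in the ring and one outside it. The two aryl-bearing carbons differ only in oxidation level, CH2 on the C4 side and CHOH on the C3 side. The fragile part is the para-hydroxybenzylic alcohol: acid ionises it (quinone methide or benzylic cation, then elimination, epimerisation or capture by a neighbouring hydroxyl to give the isomeric 2-aryl-tetrahydrofuran), hydrogenolysis can remove its oxygen, and the free phenols are easily oxidised. The real difficulty is therefore not the ring but telling the two benzylic carbons apart and fixing the exocyclic carbinol relative to C3. The key step uses the fact that C4 is joined through a CH2 to an arene while C3 is flanked by two carbons (C2 and the carbinol carbon) that can both be written as carbonyl groups: this is what remains when a cyclopropane with two acceptors on one carbon is opened at its CH2 by an aryl nucleophile and the enolate is then acylated.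

## Logic of the disconnections

**19 to 18 to 17.** The last bonds cut are the two phenolic O–CH2Ph bonds (19 from 18) and, before them, the carbinol O–Si bond (18 from 17). Free phenols and a free benzylic hydroxyl cannot pass through the organometallic, hydride and dehydration steps. The demand is that the carbinol is unmasked while the phenols are still benzylated, so that no quinone methide can form, and that the final hydrogenolysis is neutral and stopped in time.

**17 to 16.** The O1–C2 bond of the ring is cut (O1–C5 is equivalent), which gives a 1,4-diol. The ether oxygen and C5 can then be read as the alkoxy part of a lactone. The forward step must close the ring without acid and with the carbinol oxygen blocked; whichever hydroxymethyl is activated, the same ring forms, so no regiocontrol is needed.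

**16 to 15 to 14.** The two C2–H bonds are traced back to a lactone carbonyl (16 from 15) and the silyl ether to the free alcohol (15 from 14). C2 thereby becomes a carbonyl on C3, as the key step requires. The reduction must neither move the silyl group nor epimerise C3.

**14 to 13.** The carbinol C–H bond is cut, which leaves an aryl ketone. The carbinol centre becomes trigonal and C3, now between two carbonyls, becomes stereolabile, so that only C4 has to be carried as a fixed centre. One reduction must then set the carbinol and C3 together relative to C4.

**13 to 12.** The C3–H bond is replaced by a C3–CO2Et bond. C3 becomes the fully substituted carbon of a malonate-type unit, which is what acylation of a ring-opened cyclopropane enolate delivers. The ester must later leave without cleavage of the ketone.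

**12 to 3, 6 and 10.** The C3–C(=O)Ar bond and the aryl–CH2 bond are cut together. The molecule falls into three pieces, and the two aryl groups enter at different oxidation levels (arylmethyl and aroyl), so they never have to be differentiated afterwards. C4 is stored in a small bicyclic lactone. The forward step must open the cyclopropane at its CH2 only, acylate at carbon, and keep the Grignard reagent away from the acid chloride.

**3 to 1 and 2.** The two cyclopropane bonds to the malonate carbon and the lactone acyl–O bond are cut. This leads to a purchasable three-carbon chiral building block and a malonate; C5, C4 and the benzylic CH2 of the target are its three carbons. The demand is that the epoxide is opened before chloride is displaced, so that the configuration is transferred cleanly.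

**6 to 5 to 4, and 10 to 9 to 8 to 7.** The C–Mg and O–benzyl bonds on one side and the C–Cl and O–benzyl bonds on the other are cut, which gives two purchasable syringyl building blocks. Benzyl is chosen because it survives Grignard formation, chloride at high temperature, hydride and fluoride.

## Other disconnections considered

**Alternative 1:** The cut removes C2–C3 and C4–C5 at once; the ring oxygen with its two CH2 groups becomes a three-atom dipole and C3–C4 an E-alkene. In the forward direction chloromethyl (trimethylsilyl)methyl ether A2 would be desilylated by CsF to release the unsubstituted carbonyl ylide, which would add across the double bond of the N-[(E)-4-arylbut-2-enoyl] bornane-10,2-sultam A1 to give the N-acyl sultam A3 of the trans-tetrahydrofuran acid.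
- In its favour: the ring and both ring stereocentres arise in one stereospecific step, the trans relation follows from the alkene geometry, and the ring is at the right oxidation level from the start.
- Against it here: A1 is a 4-aryl-but-2-enoyl system that can move its double bond into conjugation with the electron-rich arene under fluoride. The dipole is very small and very reactive, so face discrimination by the auxiliary is the uncertain point. The acyl group of A3 must still be turned into the aryl carbinol by aryl addition and a reduction that has no lactone carbonyl to organise it.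
- Comparison: on structure both plans reach the trans ring; the alternative sets C3 and C4 by one cycloaddition, while the chosen plan buys C4 and lets C3 settle. On mechanism a concerted (3+2) addition stands against a copper-mediated opening followed by enolate acylation. On step economy after the key step the alternative is the better: it needs no lactone reduction, no cyclodehydration and no silyl protection. This gain is roughly cancelled by the steps to A1, auxiliary attachment and removal, and the separate introduction of the second aryl group. The chosen plan is preferred because its absolute configuration comes from purchased material and both aryl groups enter in one step.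

**Alternative 2:** The cut removes both aryl–carbon bonds, the one to the carbinol carbon and the one to the benzylic carbon. In the forward direction two equivalents of the aryllithium A5 (from 5 by bromine–lithium exchange) would add to the two N-methoxy-N-methylamide groups of the C2-symmetric diamide A4 to give the diketone A6.
- In its favour: one aryl reagent, a preformed ring whose trans relation is the stable one, and chelated tetrahedral intermediates that stop at the ketone. As a bond-forming step it is simpler and better precedented than the chosen key step, and on this point the alternative is the better.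
- Against it here: A6 has two equivalent ketones, yet the target needs one as the (S)-alcohol and the other as CH2. A mono-reduction would be statistical, and a later deoxygenation would have to distinguish two benzylic positions that differ only by what the first step did. The alpha-hydrogens of A4 and A6 are acidic, so enolisation by the aryllithium competes. Enantiopure A4 needs its own synthesis.
- Comparison: on structure the plans are equal for the ring (trans by thermodynamics in both), and the alternative is the better in convergence. On step economy it is shorter up to A6, but the desymmetrisation adds an uncertain number of steps. The chosen plan also brings in both aryl groups in one flask, but as arylmethyl and aroyl, so the differentiation is built in.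

**Alternative 3:** The cut removes the C3–carbinol carbon bond and the carbinol carbon–aryl bond; the carbinol carbon comes from CH2Cl2 as a one-carbon linchpin. In the forward direction (Matteson homologation) the ring boronic ester A7, carrying (S,S)-1,2-dicyclohexylethane-1,2-diol on boron, would take up dichloromethyllithium A8, and with ZnCl2 the ring carbon would migrate from boron to carbon with loss of chloride. The Grignard reagent 6 would then add to boron and its aryl group would migrate with displacement of the second chloride, to give the alpha-aryl boronic ester A9. Oxidation of the C–B bond with retention would lead to 18.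
- In its favour: the carbinol configuration is set by the diol on boron, independently of the ring. C3 migrates with retention and is never stereolabile. The sensitive C–O bond appears only at the end. For the carbinol centre this is the better of the two plans, and it is equally a one-flask three-component assembly.
- Against it here: A7 is a secondary boronic ester on an enantiopure trans-3,4-disubstituted tetrahydrofuran, so the ring, C4 and the arylmethyl side chain must all be made first. Migration of a hindered secondary ring carbon is slow. The chlorinated intermediate can epimerise by chloride exchange. The electron-rich benzylic boronic ester A9 is prone to protodeboronation.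
- Comparison: on structure the alternative solves only the carbinol and leaves the ring and C4 to earlier steps; the chosen plan forms the arylmethyl bond and the acyl bond on a building block that already holds C4. On mechanism two stereospecific 1,2-metallate shifts are more predictable than an acylation followed by a later reduction. On step economy the chosen plan is clearly shorter.

Key step: step 6

Remark: in 3 the former epoxide CH2 of 1 is the cyclopropane CH2 and the former CH2Cl carbon is the lactone OCH2 (epoxide opening before chloride displacement). 6 is used as a titrated THF solution and 10 as the crude residue after evaporation.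

## Route

Step 1
Reactants: 1 (R)-epichlorohydrin; 2 diethyl malonate
Product: 3 ethyl (1S,5R)-2-oxo-3-oxabicyclo[3.1.0]hexane-1-carboxylate
Conditions: NaOEt (1.1 equiv), EtOH, 0 °C → reflux
Reagents that add atoms: none
Why: Tandem alkylation, cyclopropanation and lactonisation: the malonate anion opens the epoxide at its CH2, the alkoxide displaces chloride to form a new epoxide, the malonate carbon attacks the epoxide CH in a 3-exo-tet closure, and the freed alkoxide lactonises onto the cis ester. The stereocentre of 1 undergoes one inversion (oxygen replaced by the malonate carbon) and becomes C5 (R) of 3, while the cis ring fusion fixes C1 (S).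

Step 2
Reactants: 4 4-bromo-2,6-dimethoxyphenol
Product: 5 2-(benzyloxy)-5-bromo-1,3-dimethoxybenzene
Conditions: BnBr, K2CO3, DMF, 60 °C
Reagents that add atoms: benzyl bromide, BrCc1ccccc1
Why: Williamson ether synthesis on the phenoxide; DMF and mild heating overcome the two flanking methoxy groups.

Step 3
Reactants: 5 2-(benzyloxy)-5-bromo-1,3-dimethoxybenzene
Product: 6 [4-(benzyloxy)-3,5-dimethoxyphenyl]magnesium bromide (titrated THF solution)
Conditions: Mg turnings (activated with BrCH2CH2Br), THF, 45 °C
Reagents that add atoms: magnesium, [Mg]
Why: Grignard formation by insertion of magnesium into the aryl C–Br bond; the ether groups are inert and the bromine has no ortho substituent.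

Step 4
Reactants: 7 syringic acid
Product: 9 4-(benzyloxy)-3,5-dimethoxybenzoic acid, via benzyl 4-(benzyloxy)-3,5-dimethoxybenzoate 8 (not isolated)
Conditions: BnBr (2.3 equiv), K2CO3, DMF, 60 °C; then NaOH (aq), MeOH, 60 °C; HCl (aq)
Reagents that add atoms: benzyl bromide, BrCc1ccccc1; sodium hydroxide, [Na+].[OH-]
Why: Double O-alkylation of phenoxide and carboxylate, then saponification of the benzyl ester in the same flask; the aryl benzyl ether is stable to hydroxide.

Step 5
Reactants: 9 4-(benzyloxy)-3,5-dimethoxybenzoic acid
Product: 10 4-(benzyloxy)-3,5-dimethoxybenzoyl chloride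
Conditions: (COCl)2, DMF (cat.), CH2Cl2, 0 °C → rt; evaporation, used crude
Reagents that add atoms: oxalyl chloride, O=C(Cl)C(Cl)=O
Why: Acid chloride formation through the chloroiminium species generated from DMF; the conditions are too mild to touch the benzyl ether.

Step 6
Reactants: 3 ethyl (1S,5R)-2-oxo-3-oxabicyclo[3.1.0]hexane-1-carboxylate; 6 [4-(benzyloxy)-3,5-dimethoxyphenyl]magnesium bromide; 10 4-(benzyloxy)-3,5-dimethoxybenzoyl chloride
Product: 12 ethyl (3S,4R)-3-[4-(benzyloxy)-3,5-dimethoxybenzoyl]-4-[4-(benzyloxy)-3,5-dimethoxybenzyl]-2-oxotetrahydrofuran-3-carboxylate, via bromomagnesium enolate 11 (not isolated)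
Conditions: 3 (1.1 equiv), CuI (10 mol %), THF, −30 °C; 6 (1.0 equiv) added slowly, −30 → 0 °C; then 10 (1.2 equiv), −30 °C → rt; NH4Cl (aq)
Reagents that add atoms: none
Why: Proposed new method: 6 transfers its aryl group to CuI to give an arylcopper species of monovalent copper, which attacks the cyclopropane CH2 of 3 from the rear in an SN2-like homoconjugate addition; the bond from that CH2 to the quaternary carbon breaks, the lactone and ester carbonyls take up the charge, and reductive elimination from the transient trivalent copper intermediate forms the aryl–CH2 bond and returns monovalent copper. The chelated bromomagnesium enolate 11 then attacks 10 at carbon in an acyl substitution and forms the C3–C(=O) bond. The closest known reaction types are the CuI-catalysed Grignard opening of this lactone with protonation of the enolate, the C-acylation of magnesium enolates of malonates by acid chlorides, and the tandem conjugate addition and enolate acylation of enones; what is new is running opening and acylation in one flask on a doubly activated cyclopropane. No ring is closed; the three-membered ring is opened. The new stereocentre is the quaternary C3, controlled by the adjacent C4: the acid chloride should approach the enolate face away from the new arylmethyl group, so the aroyl group ends up trans to it; this centre is erased in step 7, so its ratio is not critical. C4 is not involved in any bond change and keeps the configuration of 3. The step needs attack at the cyclopropane CH2 and not at a carbonyl, which the soft organocopper reagent, ring strain, double activation and low temperature should secure. It needs C- rather than O-acylation, favoured by the magnesium chelate of the 1,3-dicarbonyl unit in an ethereal solvent. It also needs the acid chloride not to meet free Grignard reagent, secured by using 6 as the limiting reagent and consuming it before 10 is added.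

Step 7
Reactants: 12 ethyl (3S,4R)-3-[4-(benzyloxy)-3,5-dimethoxybenzoyl]-4-[4-(benzyloxy)-3,5-dimethoxybenzyl]-2-oxotetrahydrofuran-3-carboxylate
Product: 13 (3S,4R)-3-[4-(benzyloxy)-3,5-dimethoxybenzoyl]-4-[4-(benzyloxy)-3,5-dimethoxybenzyl]dihydrofuran-2(3H)-one
Conditions: LiCl (3 equiv), H2O (2 equiv), DMSO, 130–140 °C
Reagents that add atoms: none
Why: Krapcho dealkoxycarbonylation: chloride attacks the ethyl group, the carboxylate loses CO2 and the enolate is protonated by water. Protonation and equilibration through the enol should leave C3 in the more stable trans arrangement, and C3 stays stereolabile until step 8.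

Step 8
Reactants: 13 (3S,4R)-3-[4-(benzyloxy)-3,5-dimethoxybenzoyl]-4-[4-(benzyloxy)-3,5-dimethoxybenzyl]dihydrofuran-2(3H)-one
Product: 14 (3S,4R)-3-{(S)-[4-(benzyloxy)-3,5-dimethoxyphenyl](hydroxy)methyl}-4-[4-(benzyloxy)-3,5-dimethoxybenzyl]dihydrofuran-2(3H)-one
Conditions: RuCl(p-cymene)[(S,S)-TsDPEN] (2 mol %), HCO2H/Et3N (5:2), DMF, 40 °C
Reagents that add atoms: none
Why: Asymmetric transfer hydrogenation with dynamic kinetic resolution by a bifunctional divalent ruthenium hydride: C3 of 13 epimerises through its enol under Et3N while C4 stays fixed, and the (S,S)-catalyst should reduce the aryl ketone to the (S)-carbinol, as it does with simple aryl alkyl ketones. The trans C3 epimer is the more stable and the less hindered, so the (3S,4R,S) isomer should predominate; it is also the isomer expected from hydride delivery anti to C4 in a chelated arrangement.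

Step 9
Reactants: 14 (3S,4R)-3-{(S)-[4-(benzyloxy)-3,5-dimethoxyphenyl](hydroxy)methyl}-4-[4-(benzyloxy)-3,5-dimethoxybenzyl]dihydrofuran-2(3H)-one
Product: 15 (3S,4R)-3-{(S)-[4-(benzyloxy)-3,5-dimethoxyphenyl][(tert-butyldimethylsilyl)oxy]methyl}-4-[4-(benzyloxy)-3,5-dimethoxybenzyl]dihydrofuran-2(3H)-one
Conditions: TBSOTf, 2,6-lutidine, CH2Cl2, −78 → 0 °C
Reagents that add atoms: tert-butyldimethylsilyl trifluoromethanesulfonate, CC(C)(C)[Si](C)(C)OS(=O)(=O)C(F)(F)F
Why: Silylation of a hindered secondary alcohol with the silyl triflate and a non-nucleophilic base; low temperature and the buffer avoid ionisation of the electron-rich benzylic position and retro-aldol cleavage.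

Step 10
Reactants: 15 (3S,4R)-3-{(S)-[4-(benzyloxy)-3,5-dimethoxyphenyl][(tert-butyldimethylsilyl)oxy]methyl}-4-[4-(benzyloxy)-3,5-dimethoxybenzyl]dihydrofuran-2(3H)-one
Product: 16 (2R,3R)-2-{(S)-[4-(benzyloxy)-3,5-dimethoxyphenyl][(tert-butyldimethylsilyl)oxy]methyl}-3-[4-(benzyloxy)-3,5-dimethoxybenzyl]butane-1,4-diol
Conditions: LiAlH4, THF, 0 °C; KNaC4H4O6 (aq)
Reagents that add atoms: none
Why: Hydride reduction of the lactone to the 1,4-diol; at 0 °C the aluminium alkoxides should not transfer the silyl group, and the buffered tartrate work-up avoids a free alkoxide. No stereocentre is touched.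

Step 11
Reactants: 16 (2R,3R)-2-{(S)-[4-(benzyloxy)-3,5-dimethoxyphenyl][(tert-butyldimethylsilyl)oxy]methyl}-3-[4-(benzyloxy)-3,5-dimethoxybenzyl]butane-1,4-diol
Product: 17 {(S)-[4-(benzyloxy)-3,5-dimethoxyphenyl][(3R,4R)-4-[4-(benzyloxy)-3,5-dimethoxybenzyl]tetrahydrofuran-3-yl]methoxy}(tert-butyl)dimethylsilane
Conditions: PPh3, DIAD, THF, 0 °C → rt
Reagents that add atoms: none
Why: Mitsunobu cyclodehydration: one primary hydroxyl becomes an alkoxyphosphonium ion and is displaced by the other in a 5-exo-tet closure. Either hydroxymethyl group gives the same ring, no stereocentre is involved, and the neutral medium spares the benzylic silyl ether.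

Step 12
Reactants: 17 {(S)-[4-(benzyloxy)-3,5-dimethoxyphenyl][(3R,4R)-4-[4-(benzyloxy)-3,5-dimethoxybenzyl]tetrahydrofuran-3-yl]methoxy}(tert-butyl)dimethylsilane
Product: 18 (S)-[4-(benzyloxy)-3,5-dimethoxyphenyl]{(3R,4R)-4-[4-(benzyloxy)-3,5-dimethoxybenzyl]tetrahydrofuran-3-yl}methanol
Conditions: Bu4NF, THF, 0 °C → rt
Reagents that add atoms: none
Why: Fluoride-induced desilylation; with both phenols still benzylated there is no phenoxide that could expel the benzylic oxygen, so the carbinol configuration is safe.

Step 13
Reactants: 18 (S)-[4-(benzyloxy)-3,5-dimethoxyphenyl]{(3R,4R)-4-[4-(benzyloxy)-3,5-dimethoxybenzyl]tetrahydrofuran-3-yl}methanol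
Product: 19 4-{(S)-hydroxy[(3R,4R)-4-(4-hydroxy-3,5-dimethoxybenzyl)tetrahydrofuran-3-yl]methyl}-2,6-dimethoxyphenol
Conditions: H2 (1 atm), 10% Pd/C, EtOAc, rt
Reagents that add atoms: none
Why: Hydrogenolysis of the two aryl benzyl ethers, which should be cleaved much faster than the secondary benzylic C–OH bond in a neutral, non-protic solvent; the reaction is stopped when 18 is consumed.

## Compound list

1 | (R)-epichlorohydrin | ClC[C@H]1CO1 | starting material
2 | diethyl malonate | CCOC(=O)CC(=O)OCC | starting material
3 | ethyl (1S,5R)-2-oxo-3-oxabicyclo[3.1.0]hexane-1-carboxylate | C1[C@H]2COC(=O)[C@@]12C(=O)OCC | intermediate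
4 | 4-bromo-2,6-dimethoxyphenol | COc1cc(Br)cc(OC)c1O | starting material
5 | 2-(benzyloxy)-5-bromo-1,3-dimethoxybenzene | COc1cc(Br)cc(OC)c1OCc1ccccc1 | intermediate
6 | [4-(benzyloxy)-3,5-dimethoxyphenyl]magnesium bromide | COc1cc([Mg]Br)cc(OC)c1OCc1ccccc1 | intermediate
7 | syringic acid (4-hydroxy-3,5-dimethoxybenzoic acid) | COc1cc(C(O)=O)cc(OC)c1O | starting material
8 | benzyl 4-(benzyloxy)-3,5-dimethoxybenzoate | COc1cc(C(=O)OCc2ccccc2)cc(OC)c1OCc1ccccc1 | intermediate
9 | 4-(benzyloxy)-3,5-dimethoxybenzoic acid | COc1cc(C(O)=O)cc(OC)c1OCc1ccccc1 | intermediate
10 | 4-(benzyloxy)-3,5-dimethoxybenzoyl chloride | COc1cc(C(Cl)=O)cc(OC)c1OCc1ccccc1 | intermediate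
11 | bromomagnesium enolate of ethyl (4R)-4-[4-(benzyloxy)-3,5-dimethoxybenzyl]-2-oxotetrahydrofuran-3-carboxylate | COc1cc(C[C@H]2COC(=O)C2=C(OCC)O[Mg]Br)cc(OC)c1OCc1ccccc1 | intermediate
12 | ethyl (3S,4R)-3-[4-(benzyloxy)-3,5-dimethoxybenzoyl]-4-[4-(benzyloxy)-3,5-dimethoxybenzyl]-2-oxotetrahydrofuran-3-carboxylate | COc1cc(C[C@H]2COC(=O)[C@]2(C(=O)OCC)C(=O)c2cc(OC)c(OCc3ccccc3)c(OC)c2)cc(OC)c1OCc1ccccc1 | intermediate
13 | (3S,4R)-3-[4-(benzyloxy)-3,5-dimethoxybenzoyl]-4-[4-(benzyloxy)-3,5-dimethoxybenzyl]dihydrofuran-2(3H)-one | COc1cc(C[C@H]2COC(=O)[C@@H]2C(=O)c2cc(OC)c(OCc3ccccc3)c(OC)c2)cc(OC)c1OCc1ccccc1 | intermediate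
14 | (3S,4R)-3-{(S)-[4-(benzyloxy)-3,5-dimethoxyphenyl](hydroxy)methyl}-4-[4-(benzyloxy)-3,5-dimethoxybenzyl]dihydrofuran-2(3H)-one | COc1cc(C[C@H]2COC(=O)[C@@H]2[C@H](O)c2cc(OC)c(OCc3ccccc3)c(OC)c2)cc(OC)c1OCc1ccccc1 | intermediate
15 | (3S,4R)-3-{(S)-[4-(benzyloxy)-3,5-dimethoxyphenyl][(tert-butyldimethylsilyl)oxy]methyl}-4-[4-(benzyloxy)-3,5-dimethoxybenzyl]dihydrofuran-2(3H)-one | COc1cc(C[C@H]2COC(=O)[C@@H]2[C@H](O[Si](C)(C)C(C)(C)C)c2cc(OC)c(OCc3ccccc3)c(OC)c2)cc(OC)c1OCc1ccccc1 | intermediate
16 | (2R,3R)-2-{(S)-[4-(benzyloxy)-3,5-dimethoxyphenyl][(tert-butyldimethylsilyl)oxy]methyl}-3-[4-(benzyloxy)-3,5-dimethoxybenzyl]butane-1,4-diol | COc1cc(C[C@@H](CO)[C@H](CO)[C@H](O[Si](C)(C)C(C)(C)C)c2cc(OC)c(OCc3ccccc3)c(OC)c2)cc(OC)c1OCc1ccccc1 | intermediate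
17 | {(S)-[4-(benzyloxy)-3,5-dimethoxyphenyl][(3R,4R)-4-[4-(benzyloxy)-3,5-dimethoxybenzyl]tetrahydrofuran-3-yl]methoxy}(tert-butyl)dimethylsilane | COc1cc(C[C@H]2COC[C@@H]2[C@H](O[Si](C)(C)C(C)(C)C)c2cc(OC)c(OCc3ccccc3)c(OC)c2)cc(OC)c1OCc1ccccc1 | intermediate
18 | (S)-[4-(benzyloxy)-3,5-dimethoxyphenyl]{(3R,4R)-4-[4-(benzyloxy)-3,5-dimethoxybenzyl]tetrahydrofuran-3-yl}methanol | COc1cc(C[C@H]2COC[C@@H]2[C@H](O)c2cc(OC)c(OCc3ccccc3)c(OC)c2)cc(OC)c1OCc1ccccc1 | intermediate
19 | 4-{(S)-hydroxy[(3R,4R)-4-(4-hydroxy-3,5-dimethoxybenzyl)tetrahydrofuran-3-yl]methyl}-2,6-dimethoxyphenol | COc1cc(C[C@H]2COC[C@@H]2[C@H](O)c2cc(OC)c(O)c(OC)c2)cc(OC)c1O | target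

## Step count and least certain steps

Total: 13 steps. Longest linear sequence: 10 steps (from 7 through steps 4, 5 and 6 to 13, or from 4 through steps 2, 3 and 6 to 13).

**Step 6 (key step).** The most likely failures are O-acylation or incomplete acylation of the hindered, chelated enolate as it forms a quaternary carbon, and consumption of the acid chloride by Grignard reagent that has not yet reacted. The fallback sets out from 3 and 6 and returns at 12. The opening is run alone under the same CuI catalysis and the enolate is protonated with aqueous NH4Cl, which should give ethyl (4R)-4-[4-(benzyloxy)-3,5-dimethoxybenzyl]-2-oxotetrahydrofuran-3-carboxylate F1 as a pair of C3 epimers. After isolation, F1 is deprotonated with NaH in THF at 0 °C and the sodium enolate is acylated at carbon with 10, the classical acylation of a substituted malonate-type enolate, to give 12.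

**Step 7.** The non-enolisable ketone of 12 sits on a carbon with two further carbonyl groups, so retro-Claisen loss of the aroyl group through attack of water at high temperature may compete with dealkylation; chloride may also open the lactone at C5. The fallback sets out from 3 and 6 and returns at 13; it changes the order of events so that the ester leaves before the ketone is present. The ester lactone F1, made as described for step 6, is dealkoxycarbonylated under the same Krapcho conditions, which are well suited to this simple lactone ester, to give (4R)-4-[4-(benzyloxy)-3,5-dimethoxybenzyl]dihydrofuran-2(3H)-one F2. Its lithium enolate (LiN(SiMe3)2, 2.1 equiv, THF, −78 °C) is acylated with 10 in a Claisen-type acylation, the second equivalent of base taking up the more acidic product, and protonation should give 13 as the trans isomer.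

**Step 8.** The intrinsic preference of the catalyst for the relation between C3 and the carbinol may oppose the trans preference of the substrate, which would lower the diastereoselectivity; the electron-rich aryl ketone may also be reduced slowly. The fallback sets out from 13 and returns at 14 and relies on substrate control: Zn(BH4)2 in Et2O at −20 °C should chelate the ketone and lactone carbonyls and deliver hydride to the ketone face anti to C4 of the trans isomer, which leads to the same (3S,4R,S) arrangement. This fallback makes no compound outside the list (entry F0).

**Step 13.** Once the phenols are free, the para-hydroxybenzylic C–O bond is activated, so over-reduction by hydrogenolysis of the carbinol may set in before both benzyl ethers are gone. The fallback sets out from 17 and returns at 19 and reverses the order of the last two steps. Hydrogenolysis of 17 (H2, 10% Pd/C, EtOAc), with the carbinol oxygen still silylated and so much less prone to cleavage, should give 4-{(S)-[(tert-butyldimethylsilyl)oxy][(3R,4R)-4-(4-hydroxy-3,5-dimethoxybenzyl)tetrahydrofuran-3-yl]methyl}-2,6-dimethoxyphenol F3. Desilylation of F3 with Bu4NF buffered with AcOH, so that no phenoxide is formed, then gives 19.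

## Further compounds

F1 | step 6 | ethyl (4R)-4-[4-(benzyloxy)-3,5-dimethoxybenzyl]-2-oxotetrahydrofuran-3-carboxylate (C3 epimers) | COc1cc(C[C@H]2COC(=O)C2C(=O)OCC)cc(OC)c1OCc1ccccc1
F2 | step 7 | (4R)-4-[4-(benzyloxy)-3,5-dimethoxybenzyl]dihydrofuran-2(3H)-one | COc1cc(C[C@H]2COC(=O)C2)cc(OC)c1OCc1ccccc1
F0 | step 8 | none | none
F3 | step 13 | 4-{(S)-[(tert-butyldimethylsilyl)oxy][(3R,4R)-4-(4-hydroxy-3,5-dimethoxybenzyl)tetrahydrofuran-3-yl]methyl}-2,6-dimethoxyphenol | COc1cc(C[C@H]2COC[C@@H]2[C@H](O[Si](C)(C)C(C)(C)C)c2cc(OC)c(O)c(OC)c2)cc(OC)c1O
A1 | alternative 1 | N-[(2E)-4-[4-(benzyloxy)-3,5-dimethoxyphenyl]but-2-enoyl]bornane-10,2-sultam (C2 of the bornane S) | COc1cc(C/C=C/C(=O)N2[C@H]3C[C@@H]4CC[C@@]3(CS2(=O)=O)C4(C)C)cc(OC)c1OCc1ccccc1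
A2 | alternative 1 | chloromethyl (trimethylsilyl)methyl ether | ClCOC[Si](C)(C)C
A3 | alternative 1 | N-{[(3R,4R)-4-[4-(benzyloxy)-3,5-dimethoxybenzyl]tetrahydrofuran-3-yl]carbonyl}bornane-10,2-sultam (C2 of the bornane S) | COc1cc(C[C@H]2COC[C@@H]2C(=O)N2[C@H]3C[C@@H]4CC[C@@]3(CS2(=O)=O)C4(C)C)cc(OC)c1OCc1ccccc1
A4 | alternative 2 | (3R,4R)-N3,N4-dimethoxy-N3,N4-dimethyltetrahydrofuran-3,4-dicarboxamide | CON(C)C(=O)[C@H]1COC[C@@H]1C(=O)N(C)OC
A5 | alternative 2 | [4-(benzyloxy)-3,5-dimethoxyphenyl]lithium | [Li]c1cc(OC)c(OCc2ccccc2)c(OC)c1
A6 | alternative 2 | [(3R,4R)-tetrahydrofuran-3,4-diyl]bis{[4-(benzyloxy)-3,5-dimethoxyphenyl]methanone} | COc1cc(C(=O)[C@H]2COC[C@@H]2C(=O)c2cc(OC)c(OCc3ccccc3)c(OC)c2)cc(OC)c1OCc1ccccc1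
A7 | alternative 3 | (4S,5S)-2-[(3R,4R)-4-[4-(benzyloxy)-3,5-dimethoxybenzyl]tetrahydrofuran-3-yl]-4,5-dicyclohexyl-1,3,2-dioxaborolane | COc1cc(C[C@H]2COC[C@@H]2B2O[C@@H](C3CCCCC3)[C@H](C3CCCCC3)O2)cc(OC)c1OCc1ccccc1
A8 | alternative 3 | dichloromethyllithium | [Li]C(Cl)Cl
A9 | alternative 3 | (4S,5S)-2-{(S)-[4-(benzyloxy)-3,5-dimethoxyphenyl][(3R,4R)-4-[4-(benzyloxy)-3,5-dimethoxybenzyl]tetrahydrofuran-3-yl]methyl}-4,5-dicyclohexyl-1,3,2-dioxaborolane | COc1cc(C[C@H]2COC[C@@H]2[C@H](B2O[C@@H](C3CCCCC3)[C@H](C3CCCCC3)O2)c2cc(OC)c(OCc3ccccc3)c(OC)c2)cc(OC)c1OCc1ccccc1
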